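**Strategy**

Ring D is read as a folded triketide: its hydroxyls at D2, D4 and D6 are the carbonyl oxygens of a 3,5-dioxohexanoate, so the ring is cut at the D5–D6 bond. The key step closes ring D by intramolecular Claisen acylation of the benzylic carbon (future D5, already carrying ring E) at the ester carbon (future D6) and aromatises in the same operation. Its precursor is an open-chain methyl 2-aryloxy-6-aryl-3,5-dioxohexanoate, in which the congested D1–O–ring C ether is still a plain alkyl aryl ether and the D5–ring E biaryl bond a benzylic C–C bond. Two such arms are then joined to the ring A–ring B core by double Ullmann etherification and demethylated.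

Key step: step 8

Remark (lettering and assumption): ring A is the 3,5-dihydroxyphenoxy group, ring B the central ring with three aryloxy groups, ring C the 2,6-dihydroxy-1,4-dioxygenated ring, ring D the phloroglucinol ring (D1 ether oxygen to ring C, D5 bond to ring E), ring E the 2,4,6-trihydroxyphenyl group. The target has no stereocentre, and the symmetric ring E makes the biaryl axis non-stereogenic, so no stereocontrol is required.

**Route**

Step 1
Reactants: 1 syringaldehyde
Product: 2 4-(benzyloxy)-3,5-dimethoxybenzaldehyde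
Conditions: BnBr, K2CO3, DMF, 60 °C
Reagents that add atoms: benzyl bromide, BrCc1ccccc1
Why: Williamson O-benzylation of the only phenol masks the oxygen that will later be joined to ring B.

Step 2
Reactants: 2 4-(benzyloxy)-3,5-dimethoxybenzaldehyde
Product: 4 4-(benzyloxy)-3,5-dimethoxyphenol, via aryl formate 3 (not isolated)
Conditions: mCPBA, CH2Cl2, 0 °C to rt; aq. NaHCO3 wash; then K2CO3 (cat.), MeOH, rt
Reagents that add atoms: mCPBA, OOC(=O)c1cccc(Cl)c1
Why: Baeyer–Villiger (Dakin-type) oxidation, in which the electron-rich aryl group migrates in the peracid adduct to give the aryl formate, whose methanolysis releases the phenol.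

Step 3
Reactants: 4 4-(benzyloxy)-3,5-dimethoxyphenol; 5 methyl 2-chloroacetoacetate
Product: 6 methyl 2-[4-(benzyloxy)-3,5-dimethoxyphenoxy]-3-oxobutanoate (racemic at C2)
Conditions: K2CO3, KI (cat.), acetone, 56 °C
Reagents that add atoms: none
Why: Williamson-type SN2 displacement of the doubly activated chloride by the phenoxide makes the future D1–O bond as an unhindered alkyl aryl ether; the new centre is racemic and enolisable, which does not matter because it becomes an aromatic carbon.

Step 4
Reactants: 7 1,3,5-trimethoxybenzene; 8 methyl chlorooxoacetate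
Product: 9 methyl oxo(2,4,6-trimethoxyphenyl)acetate
Conditions: AlCl3 (1.1 equiv), CH2Cl2, −10 °C to 0 °C
Reagents that add atoms: none
Why: Friedel–Crafts acylation of the very nucleophilic arene stops after one acylation because the keto ester deactivates the ring, and the three equivalent positions leave no regiochemical question.

Step 5
Reactants: 9 methyl oxo(2,4,6-trimethoxyphenyl)acetate
Product: 10 methyl (2,4,6-trimethoxyphenyl)acetate
Conditions: Et3SiH (3 equiv), CF3CO2H, CH2Cl2, 0 °C to rt
Reagents that add atoms: none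
Why: Ionic hydrogenation reduces the aryl ketone to CH2 by hydride transfer, ionisation of the benzylic alcohol to a cation stabilised by three methoxy groups and a second hydride transfer, and it leaves the ester untouched.

Step 6
Reactants: 10 methyl (2,4,6-trimethoxyphenyl)acetate
Product: 11 N-methoxy-N-methyl-2-(2,4,6-trimethoxyphenyl)acetamide
Conditions: MeNH(OMe)·HCl, iPrMgCl, THF, −20 °C to 0 °C
Reagents that add atoms: N,O-dimethylhydroxylamine hydrochloride, CNOC.Cl
Why: Weinreb amide formation by aminolysis of the ester with the magnesium amide of N,O-dimethylhydroxylamine, which adds to the ester faster than it enolises it.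

Step 7
Reactants: 6 methyl 2-[4-(benzyloxy)-3,5-dimethoxyphenoxy]-3-oxobutanoate; 11 N-methoxy-N-methyl-2-(2,4,6-trimethoxyphenyl)acetamide
Product: 13 methyl 2-[4-(benzyloxy)-3,5-dimethoxyphenoxy]-3,5-dioxo-6-(2,4,6-trimethoxyphenyl)hexanoate (racemic at C2), via dilithium dienolate 12 (not isolated)
Conditions: 6 (2 equiv), LiN(iPr)2 (4.2 equiv), THF, −78 °C to 0 °C; then 11, −78 °C to 0 °C; cold 1 M HCl
Reagents that add atoms: none
Why: γ-Acylation of a β-keto ester dianion (Claisen-type acylation): the second deprotonation places the reactive carbanion on the terminal methyl group, which adds to the Weinreb amide to give a chelated tetrahedral adduct that collapses only on quench, so the chain stops at the 3,5-dioxo ester.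

Step 8
Reactants: 13 methyl 2-[4-(benzyloxy)-3,5-dimethoxyphenoxy]-3,5-dioxo-6-(2,4,6-trimethoxyphenyl)hexanoate
Product: 15 2-[4-(benzyloxy)-3,5-dimethoxyphenoxy]-4-(2,4,6-trimethoxyphenyl)benzene-1,3,5-triol, via cyclohexane-1,3,5-trione 14 (not isolated)
Conditions: Mg(OMe)2 (6 equiv), MeOH, 65 °C, argon; then 1 M HCl
Reagents that add atoms: none
Why: Methoxide equilibrates the enolates of 13, and magnesium chelation of the 3,5-diketone leaves C2–H in place so that the ester, inductively activated by the α-aryloxy group, remains an acyl acceptor; further enolisation toward C6 gives the dienolate whose benzylic carbon adds to the ester carbonyl, and loss of methoxide gives trione 14, which enolises at once to the phloroglucinol. The closest known reaction is the biomimetic Claisen (Dieckmann-type) cyclisation of 3,5-dioxoalkanoates and related triketo esters to phloroglucinols. Ring D closes by a 6-(enolendo)-exo-trig acyl substitution that forms the D5–D6 bond. No stereocentre is created, and the racemic centre at C2 and the sp3 centres of 14 vanish on aromatisation. The step needs acylation at carbon C6 to win over acylation at the C5 enolate oxygen (lactonisation to a 4-hydroxy-2-pyranone) and over retro-Claisen cleavage: the lactone is reopened by Mg(OMe)2 in methanol whereas aromatisation to the phloroglucinolate is irreversible, the ketones are protected as enolates, and C4, the other carbon nucleophile, could only close a four-membered ring.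

Step 9
Reactants: 15 2-[4-(benzyloxy)-3,5-dimethoxyphenoxy]-4-(2,4,6-trimethoxyphenyl)benzene-1,3,5-triol
Product: 16 2-[4-(benzyloxy)-3,5-dimethoxyphenoxy]-1,3,5-trimethoxy-4-(2,4,6-trimethoxyphenyl)benzene
Conditions: Me2SO4 (4.5 equiv), K2CO3, acetone, 56 °C, argon
Reagents that add atoms: dimethyl sulfate, COS(=O)(=O)OC
Why: Williamson O-methylation with the hard electrophile dimethyl sulfate and carbonate in acetone, conditions under which phloroglucinols are alkylated on oxygen and not on carbon.

Step 10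
Reactants: 16 2-[4-(benzyloxy)-3,5-dimethoxyphenoxy]-1,3,5-trimethoxy-4-(2,4,6-trimethoxyphenyl)benzene
Product: 17 2,6-dimethoxy-4-[2,4,6-trimethoxy-3-(2,4,6-trimethoxyphenyl)phenoxy]phenol
Conditions: H2 (1 atm), Pd/C (10 wt%), EtOAc/MeOH, rt
Reagents that add atoms: none
Why: Catalytic hydrogenolysis cleaves only the benzylic C–O bond and frees the phenol of ring C, while methyl ethers, the diaryl ether and the biaryl are inert.

Step 11
Reactants: 18 2,6-dibromo-4-methoxyphenol; 19 3,5-dimethoxyphenylboronic acid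
Product: 20 1,3-dibromo-2-(3,5-dimethoxyphenoxy)-5-methoxybenzene
Conditions: Cu(OAc)2 (1 equiv), pyridine, 4 Å molecular sieves, CH2Cl2, dry air, rt
Reagents that add atoms: none
Why: Chan–Lam coupling forms the ring A–ring B ether at room temperature by transmetalation of the arylboronic acid to a copper phenoxide and reductive elimination from trivalent copper, a process that tolerates 2,6-dihalophenols and leaves both C–Br bonds intact, with oxygen returning copper to the divalent state.

Step 12
Reactants: 17 2,6-dimethoxy-4-[2,4,6-trimethoxy-3-(2,4,6-trimethoxyphenyl)phenoxy]phenol; 20 1,3-dibromo-2-(3,5-dimethoxyphenoxy)-5-methoxybenzene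
Product: 22 1,3-bis{2,6-dimethoxy-4-[2,4,6-trimethoxy-3-(2,4,6-trimethoxyphenyl)phenoxy]phenoxy}-2-(3,5-dimethoxyphenoxy)-5-methoxybenzene, via monoether bromide 21 (not isolated)
Conditions: 17 (2.4 equiv), CuI (20 mol%), picolinic acid (40 mol%), K3PO4, DMSO, 110 °C, argon
Reagents that add atoms: none
Why: Twofold Ullmann diaryl ether synthesis with the CuI–picolinic acid system, which is known to couple 2,6-disubstituted phenols with ortho-substituted aryl bromides; excess phenoxide carries the monoether bromide through the second substitution.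

Step 13
Reactants: 22 1,3-bis{2,6-dimethoxy-4-[2,4,6-trimethoxy-3-(2,4,6-trimethoxyphenyl)phenoxy]phenoxy}-2-(3,5-dimethoxyphenoxy)-5-methoxybenzene
Product: 23 3,5-bis{2,6-dihydroxy-4-[2,4,6-trihydroxy-3-(2,4,6-trihydroxyphenyl)phenoxy]phenoxy}-4-(3,5-dihydroxyphenoxy)phenol (CNP0227063.0)
Conditions: BBr3 (60 equiv), CH2Cl2, −78 °C to rt, argon; then H2O, 0 °C
Reagents that add atoms: none
Why: BBr3 demethylation cleaves all nineteen aryl methyl ethers by complexation of each methoxy oxygen and SN2 attack of bromide on the methyl group, while diaryl ether and biaryl bonds offer no sp3 carbon and should survive.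

**Compound list**

1 | syringaldehyde (4-hydroxy-3,5-dimethoxybenzaldehyde) | COc1cc(C=O)cc(OC)c1O | starting material
2 | 4-(benzyloxy)-3,5-dimethoxybenzaldehyde | COc1cc(C=O)cc(OC)c1OCc1ccccc1 | intermediate
3 | 4-(benzyloxy)-3,5-dimethoxyphenyl formate | COc1cc(OC=O)cc(OC)c1OCc1ccccc1 | intermediate (not isolated)
4 | 4-(benzyloxy)-3,5-dimethoxyphenol | COc1cc(O)cc(OC)c1OCc1ccccc1 | intermediate
5 | methyl 2-chloroacetoacetate (methyl 2-chloro-3-oxobutanoate, racemic) | COC(=O)C(Cl)C(C)=O | starting material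
6 | methyl 2-[4-(benzyloxy)-3,5-dimethoxyphenoxy]-3-oxobutanoate (racemic) | COC(=O)C(Oc1cc(OC)c(OCc2ccccc2)c(OC)c1)C(C)=O | intermediate
7 | 1,3,5-trimethoxybenzene | COc1cc(OC)cc(OC)c1 | starting material
8 | methyl chlorooxoacetate | COC(=O)C(Cl)=O | starting material
9 | methyl oxo(2,4,6-trimethoxyphenyl)acetate | COC(=O)C(=O)c1c(OC)cc(OC)cc1OC | intermediate
10 | methyl (2,4,6-trimethoxyphenyl)acetate | COC(=O)Cc1c(OC)cc(OC)cc1OC | intermediate
11 | N-methoxy-N-methyl-2-(2,4,6-trimethoxyphenyl)acetamide | CON(C)C(=O)Cc1c(OC)cc(OC)cc1OC | intermediate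
12 | dilithium dienolate of 6 (deprotonated at C2 and at the terminal methyl; enolate geometry undefined) | [Li+].[Li+].COC([O-])=C(Oc1cc(OC)c(OCc2ccccc2)c(OC)c1)C(=C)[O-] | intermediate (not isolated)
13 | methyl 2-[4-(benzyloxy)-3,5-dimethoxyphenoxy]-3,5-dioxo-6-(2,4,6-trimethoxyphenyl)hexanoate (racemic at C2, partly enolised) | COC(=O)C(Oc1cc(OC)c(OCc2ccccc2)c(OC)c1)C(=O)CC(=O)Cc1c(OC)cc(OC)cc1OC | intermediate (key-step precursor)
14 | 2-[4-(benzyloxy)-3,5-dimethoxyphenoxy]-4-(2,4,6-trimethoxyphenyl)cyclohexane-1,3,5-trione (mixture of diastereomers, present as enolates) | O=C1CC(=O)C(c2c(OC)cc(OC)cc2OC)C(=O)C1Oc1cc(OC)c(OCc2ccccc2)c(OC)c1 | intermediate (not isolated)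
15 | 2-[4-(benzyloxy)-3,5-dimethoxyphenoxy]-4-(2,4,6-trimethoxyphenyl)benzene-1,3,5-triol | Oc1cc(O)c(-c2c(OC)cc(OC)cc2OC)c(O)c1Oc1cc(OC)c(OCc2ccccc2)c(OC)c1 | intermediate (key-step product)
16 | 2-[4-(benzyloxy)-3,5-dimethoxyphenoxy]-1,3,5-trimethoxy-4-(2,4,6-trimethoxyphenyl)benzene | COc1cc(OC)c(-c2c(OC)cc(OC)cc2OC)c(OC)c1Oc1cc(OC)c(OCc2ccccc2)c(OC)c1 | intermediate
17 | 2,6-dimethoxy-4-[2,4,6-trimethoxy-3-(2,4,6-trimethoxyphenyl)phenoxy]phenol | COc1cc(OC)c(-c2c(OC)cc(OC)cc2OC)c(OC)c1Oc1cc(OC)c(O)c(OC)c1 | intermediate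
18 | 2,6-dibromo-4-methoxyphenol | COc1cc(Br)c(O)c(Br)c1 | starting material
19 | 3,5-dimethoxyphenylboronic acid | COc1cc(OC)cc(B(O)O)c1 | starting material
20 | 1,3-dibromo-2-(3,5-dimethoxyphenoxy)-5-methoxybenzene | COc1cc(Br)c(Oc2cc(OC)cc(OC)c2)c(Br)c1 | intermediate
21 | 1-bromo-3-{2,6-dimethoxy-4-[2,4,6-trimethoxy-3-(2,4,6-trimethoxyphenyl)phenoxy]phenoxy}-2-(3,5-dimethoxyphenoxy)-5-methoxybenzene | COc1cc(Br)c(Oc2cc(OC)cc(OC)c2)c(Oc2c(OC)cc(Oc3c(OC)cc(OC)c(-c4c(OC)cc(OC)cc4OC)c3OC)cc2OC)c1 | intermediate (not isolated)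
22 | 1,3-bis{2,6-dimethoxy-4-[2,4,6-trimethoxy-3-(2,4,6-trimethoxyphenyl)phenoxy]phenoxy}-2-(3,5-dimethoxyphenoxy)-5-methoxybenzene (nonadeca-O-methyl ether of the target) | COc1cc(Oc2c(OC)cc(Oc3c(OC)cc(OC)c(-c4c(OC)cc(OC)cc4OC)c3OC)cc2OC)c(Oc2cc(OC)cc(OC)c2)c(Oc2c(OC)cc(Oc3c(OC)cc(OC)c(-c4c(OC)cc(OC)cc4OC)c3OC)cc2OC)c1 | intermediate
23 | 3,5-bis{2,6-dihydroxy-4-[2,4,6-trihydroxy-3-(2,4,6-trihydroxyphenyl)phenoxy]phenoxy}-4-(3,5-dihydroxyphenoxy)phenol, CNP0227063.0 (achiral) | Oc1cc(O)cc(Oc2c(Oc3c(O)cc(Oc4c(O)cc(O)c(-c5c(O)cc(O)cc5O)c4O)cc3O)cc(O)cc2Oc2c(O)cc(Oc3c(O)cc(O)c(-c4c(O)cc(O)cc4O)c3O)cc2O)c1 | target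

**Count**

Total step count: 13. Longest linear sequence: 9 steps (steps 1, 2, 3, 7, 8, 9, 10, 12, 13, from syringaldehyde).

**Steps most likely to fail, with fallbacks**

Risk 1, step 8 (ring D closure). Enolisation at C2 may turn the ester into an unreactive enolate, so that carbon acylation is outrun by lactonisation through oxygen or by retro-Claisen cleavage of the chain. The fallback takes ring D from a preformed arene and uses known chemistry only; it sets out from 7 and returns at 16.
- 7 is iodinated (NIS, MeCN, rt) to 2-iodo-1,3,5-trimethoxybenzene F1.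
- F1 is homocoupled (Cu powder, DMF, 150 °C; classical Ullmann biaryl synthesis, where symmetry removes any cross-coupling problem) to 2,2',4,4',6,6'-hexamethoxybiphenyl F2.
- Monobromination (NBS, 1 equiv, MeCN, 0 °C; the four free positions are equivalent) gives 3-bromo-2,2',4,4',6,6'-hexamethoxybiphenyl F3.
- Palladium-catalysed hydroxylation (Pd2(dba)3, tBuXPhos, KOH, dioxane/H2O, 100 °C) gives 2,2',4,4',6,6'-hexamethoxybiphenyl-3-ol F4.
- Commercial 4-bromo-2,6-dimethoxyphenol is benzylated (BnBr, K2CO3, DMF) to 2-(benzyloxy)-5-bromo-1,3-dimethoxybenzene F5, a bromide without ortho substituents.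
- Ullmann etherification of F4 with F5 (CuI, picolinic acid, K3PO4, DMSO, 110 °C) should give 16, from which steps 10, 12 and 13 follow unchanged.

Risk 2, step 12 (double Ullmann etherification). The second C–O coupling, at a bromide flanked by an aryloxy group on a ring that already carries two, may stall, and hydrodebromination or oxidation of the electron-rich phenoxide may take over. The fallback replaces copper coupling by nucleophilic aromatic substitution and attaches ring A last; it sets out from 17 and returns at 22.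
- Two equivalents of 17 displace both fluorides of commercial 2,6-difluoro-4-methoxybenzaldehyde (COc1cc(F)c(C=O)c(F)c1; Cs2CO3, DMSO, 100 °C; each fluoride is ortho to the activating formyl group) to give 2,6-bis{2,6-dimethoxy-4-[2,4,6-trimethoxy-3-(2,4,6-trimethoxyphenyl)phenoxy]phenoxy}-4-methoxybenzaldehyde F6.
- Baeyer–Villiger oxidation as in step 2 (mCPBA, CH2Cl2; then K2CO3 cat., MeOH) passes through 2,6-bis{2,6-dimethoxy-4-[2,4,6-trimethoxy-3-(2,4,6-trimethoxyphenyl)phenoxy]phenoxy}-4-methoxyphenyl formate F7.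
- Methanolysis of F7 gives 2,6-bis{2,6-dimethoxy-4-[2,4,6-trimethoxy-3-(2,4,6-trimethoxyphenyl)phenoxy]phenoxy}-4-methoxyphenol F8.
- Chan–Lam coupling of F8 with 19 under the conditions of step 11 should install ring A and give 22.

Risk 3, step 7 (dianion acylation). Proton transfer from the benzylic CH2 of 11, or from the acidic product, to dianion 12 may quench the nucleophile before the C–C bond forms. The fallback replaces acylation by aldol addition and oxidation; it sets out from 11 and 6 and returns at 13.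
- 11 is reduced (iBu2AlH, THF, −78 °C) to (2,4,6-trimethoxyphenyl)acetaldehyde F9.
- Dianion 12, made from 6 as in step 7, adds to F9 at −78 °C, where carbonyl addition outruns enolisation, to give methyl 2-[4-(benzyloxy)-3,5-dimethoxyphenoxy]-5-hydroxy-3-oxo-6-(2,4,6-trimethoxyphenyl)hexanoate F10 (mixture of diastereomers).
- Oxidation of the secondary alcohol with Dess–Martin periodinane (CH2Cl2, rt) should give 13.

**Further compounds**

F1 | step 8 | 2-iodo-1,3,5-trimethoxybenzene | COc1cc(OC)c(I)c(OC)c1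
F2 | step 8 | 2,2',4,4',6,6'-hexamethoxybiphenyl | COc1cc(OC)c(-c2c(OC)cc(OC)cc2OC)c(OC)c1
F3 | step 8 | 3-bromo-2,2',4,4',6,6'-hexamethoxybiphenyl | COc1cc(OC)c(-c2c(OC)cc(OC)cc2OC)c(OC)c1Br
F4 | step 8 | 2,2',4,4',6,6'-hexamethoxybiphenyl-3-ol | COc1cc(OC)c(-c2c(OC)cc(OC)cc2OC)c(OC)c1O
F5 | step 8 | 2-(benzyloxy)-5-bromo-1,3-dimethoxybenzene | COc1cc(Br)cc(OC)c1OCc1ccccc1
F6 | step 12 | 2,6-bis{2,6-dimethoxy-4-[2,4,6-trimethoxy-3-(2,4,6-trimethoxyphenyl)phenoxy]phenoxy}-4-methoxybenzaldehyde | COc1cc(Oc2c(OC)cc(Oc3c(OC)cc(OC)c(-c4c(OC)cc(OC)cc4OC)c3OC)cc2OC)c(C=O)c(Oc2c(OC)cc(Oc3c(OC)cc(OC)c(-c4c(OC)cc(OC)cc4OC)c3OC)cc2OC)c1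
F7 | step 12 | 2,6-bis{2,6-dimethoxy-4-[2,4,6-trimethoxy-3-(2,4,6-trimethoxyphenyl)phenoxy]phenoxy}-4-methoxyphenyl formate | COc1cc(Oc2c(OC)cc(Oc3c(OC)cc(OC)c(-c4c(OC)cc(OC)cc4OC)c3OC)cc2OC)c(OC=O)c(Oc2c(OC)cc(Oc3c(OC)cc(OC)c(-c4c(OC)cc(OC)cc4OC)c3OC)cc2OC)c1
F8 | step 12 | 2,6-bis{2,6-dimethoxy-4-[2,4,6-trimethoxy-3-(2,4,6-trimethoxyphenyl)phenoxy]phenoxy}-4-methoxyphenol | COc1cc(Oc2c(OC)cc(Oc3c(OC)cc(OC)c(-c4c(OC)cc(OC)cc4OC)c3OC)cc2OC)c(O)c(Oc2c(OC)cc(Oc3c(OC)cc(OC)c(-c4c(OC)cc(OC)cc4OC)c3OC)cc2OC)c1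
F9 | step 7 | (2,4,6-trimethoxyphenyl)acetaldehyde | O=CCc1c(OC)cc(OC)cc1OC
F10 | step 7 | methyl 2-[4-(benzyloxy)-3,5-dimethoxyphenoxy]-5-hydroxy-3-oxo-6-(2,4,6-trimethoxyphenyl)hexanoate (mixture of diastereomers) | COC(=O)C(Oc1cc(OC)c(OCc2ccccc2)c(OC)c1)C(=O)CC(O)Cc1c(OC)cc(OC)cc1OC
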